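**Plan**
- The target is a depside. The retrosynthesis cuts both bonds at its ester carbonyl: C1 of the 4-hydroxy-2-methoxy-6-propylphenyl ring (ring A) to C(=O), and C(=O) to O4 of the divaric acid ring (ring B).
- The feature that allows this: the carbonyl is a single carbon held between an sp2 carbon (C1 of ring A, flanked by 2-OMe and 6-propyl) and a phenolic oxygen (O4 of ring B, the one hydroxyl of that ring not hydrogen-bonded to the C1 carboxyl). It can therefore enter as carbon monoxide between an aryl iodide and a phenol.
- Both benzene rings are bought ready-made as divarinol; no ring is formed. Ring A arm: mono-O-benzylation, iodination ortho to the free hydroxyl and para to the benzyl ether, then O-methylation. Ring B arm: carboxylation and benzyl ester formation.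
- The two arms are joined through CO in the palladium-catalysed coupling; one hydrogenolysis then frees the 4-hydroxyl of ring A and the carboxylic acid of ring B.
- Stereochemistry: the target has no stereocentre and no configurationally stable axis, so nothing has to be set.

Key step: step 6

Remark: the target SMILES carries no stereodescriptor and the molecule is achiral, so the compound as drawn is the single species to be made.

**Step 1**
Reactants: 1 divarinol (5-propylbenzene-1,3-diol); 2 benzyl bromide
Product: 3 3-(benzyloxy)-5-propylphenol
Conditions: BnBr (0.8 equiv), K2CO3 (1.0 equiv), acetone, reflux; excess 1 recovered by chromatography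
Reagents that add atoms: none
Why: Williamson ether synthesis on a symmetrical diol whose two hydroxyls are equivalent, so with the diol in excess statistical mono-O-benzylation should prevail and unreacted diol and bis-ether are separable.

**Step 2**
Reactants: 3 3-(benzyloxy)-5-propylphenol
Product: 4 5-(benzyloxy)-2-iodo-3-propylphenol
Conditions: I2 (1.0 equiv), NaHCO3, THF/H2O (1:1), 0 °C
Reagents that add atoms: iodine, II
Why: Electrophilic aromatic iodination of the phenol(ate), in which the position ortho to the free hydroxyl and para to the benzyl ether is doubly activated and has the smallest neighbours (OH and propyl), in line with the iodine/bicarbonate iodination of 3-alkoxyphenols to 2-iodo-5-alkoxyphenols.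

**Step 3**
Reactants: 4 5-(benzyloxy)-2-iodo-3-propylphenol
Product: 5 5-(benzyloxy)-2-iodo-1-methoxy-3-propylbenzene
Conditions: MeI, K2CO3, acetone, reflux
Reagents that add atoms: iodomethane, CI
Why: Williamson O-methylation of the phenol, which stays accessible to the small electrophile despite the ortho iodine, while the aryl iodide and the benzyl ether are inert to K2CO3/MeI.

**Step 4**
Reactants: 1 divarinol (5-propylbenzene-1,3-diol)
Product: 6 divaric acid (2,4-dihydroxy-6-propylbenzoic acid)
Conditions: MeOMgOCO2Me (2 M in DMF, excess), 120 °C, N2 sweep; then ice-cold aq. HCl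
Reagents that add atoms: methyl magnesium carbonate (Stiles reagent), COC(=O)O[Mg]OC
Why: Stiles carboxylation (Kolbe–Schmitt type), in which the magnesium phenoxide delivers CO2 to the ortho carbon that is also para to the second hydroxyl, as in the conversion of olivetol into olivetolic acid, and the magnesium salicylate chelate holds the product against decarboxylation until the cold acidic work-up.

**Step 5**
Reactants: 6 divaric acid; 2 benzyl bromide
Product: 7 benzyl divarate (benzyl 2,4-dihydroxy-6-propylbenzoate)
Conditions: BnBr (1.05 equiv), KHCO3, DMF, rt
Reagents that add atoms: none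
Why: SN2 O-alkylation of the carboxylate, since hydrogen carbonate deprotonates only the carboxylic acid and benzyl bromide should therefore esterify it and leave both phenols free, as in the preparation of benzyl orsellinate.

**Step 6**
Reactants: 5 5-(benzyloxy)-2-iodo-1-methoxy-3-propylbenzene; 7 benzyl divarate (1.2 equiv); 8 carbon monoxide
Product: 9 benzyl 4-{[4-(benzyloxy)-2-methoxy-6-propylbenzoyl]oxy}-2-hydroxy-6-propylbenzoate
Conditions: Pd(OAc)2 (5 mol %), Xantphos (6 mol %), CO (1 atm, balloon), Et3N (3 equiv), toluene, 90 °C
Reagents that add atoms: none
Why: Pd(0)/Xantphos adds oxidatively into the C1–I bond of 5, CO inserts into the aryl–palladium bond to give an aroylpalladium iodide, the 4-phenoxide of 7 (formed with Et3N) replaces iodide on palladium, and C–O reductive elimination releases ester 9 and Pd(0). The closest known reaction type is the palladium-catalysed aryloxycarbonylation of aryl iodides with phenols (Heck carbonylation), which is known to accept 2,6-disubstituted aryl halides. No ring closes and no stereocentre arises; the two skeletal bonds C1(ring A)–C(=O) and C(=O)–O4(ring B) form in one operation. The step needs chemoselectivity between the two phenols of 7: the 2-hydroxyl is tied into a hydrogen bond with the benzyl ester carbonyl and is less acidic and less nucleophilic, so only the 4-hydroxyl, para to the ester, should be engaged. It also needs CO insertion to outrun direct C–O coupling and proto-deiodination; the ortho methoxy and propyl groups on the aryl–palladium species should speed migratory insertion and the final reductive elimination, and because the ester is assembled on the metal no tetrahedral intermediate at the crowded carbonyl is required. A small excess of 7 should suppress a second acylation at the 2-hydroxyl of 9.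

**Step 7**
Reactants: 9 benzyl 4-{[4-(benzyloxy)-2-methoxy-6-propylbenzoyl]oxy}-2-hydroxy-6-propylbenzoate
Product: 10 2-hydroxy-4-[(4-hydroxy-2-methoxy-6-propylbenzoyl)oxy]-6-propylbenzoic acid (CNP0147807.0)
Conditions: H2 (1 atm), 10% Pd/C, EtOAc, rt
Reagents that add atoms: none
Why: Heterogeneous catalytic hydrogenolysis cleaves the two benzylic C–O bonds (aryl benzyl ether and benzyl ester) to toluene, while the aryl ester, the methyl ether and the propyl chains have no benzylic C–O bond and should survive neutral conditions at room temperature.

**Compound list**
1 | divarinol (5-propylbenzene-1,3-diol) | CCCc1cc(O)cc(O)c1 | starting material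
2 | benzyl bromide | BrCc1ccccc1 | starting material
3 | 3-(benzyloxy)-5-propylphenol | CCCc1cc(O)cc(OCc2ccccc2)c1 | intermediate
4 | 5-(benzyloxy)-2-iodo-3-propylphenol | CCCc1cc(OCc2ccccc2)cc(O)c1I | intermediate
5 | 5-(benzyloxy)-2-iodo-1-methoxy-3-propylbenzene | CCCc1cc(OCc2ccccc2)cc(OC)c1I | intermediate
6 | divaric acid (2,4-dihydroxy-6-propylbenzoic acid) | CCCc1cc(O)cc(O)c1C(=O)O | intermediate
7 | benzyl divarate (benzyl 2,4-dihydroxy-6-propylbenzoate) | CCCc1cc(O)cc(O)c1C(=O)OCc1ccccc1 | intermediate
8 | carbon monoxide | [C-]#[O+] | starting material
9 | benzyl 4-{[4-(benzyloxy)-2-methoxy-6-propylbenzoyl]oxy}-2-hydroxy-6-propylbenzoate | CCCc1cc(OC(=O)c2c(CCC)cc(OCc3ccccc3)cc2OC)cc(O)c1C(=O)OCc1ccccc1 | intermediate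
10 | 2-hydroxy-4-[(4-hydroxy-2-methoxy-6-propylbenzoyl)oxy]-6-propylbenzoic acid | CCCc1cc(OC(=O)c2c(CCC)cc(O)cc2OC)cc(O)c1C(=O)O | target

Total step count: 7
Longest linear sequence: 5 steps (steps 1, 2, 3, 6, 7); the ring B arm (steps 4, 5) joins at step 6.

**Steps most likely to fail**

1. Step 6. The aroylpalladium species from the doubly ortho-substituted, electron-rich iodide may be captured slowly by the phenoxide, so that proto-deiodination, direct aryl ether formation or catalyst deactivation under CO could take over. The fallback sets out from 5 and moves the carbonyl source to CO2 with a separate acylation. Iodine–magnesium exchange with i-PrMgCl·LiCl in THF (0 °C to rt) should give [4-(benzyloxy)-2-methoxy-6-propylphenyl]magnesium chloride F1. This is quenched with CO2 gas and acidified to 4-(benzyloxy)-2-methoxy-6-propylbenzoic acid F2. Trifluoroacetic anhydride in toluene at rt then converts F2 into 4-(benzyloxy)-2-methoxy-6-propylbenzoic trifluoroacetic anhydride F3. F3 should ionise to a donor-stabilised acylium ion and acylate the 4-hydroxyl of 7 (the classical depside esterification). The route is rejoined at 9.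

2. Step 2. Electrophilic attack may spread over the three activated ring positions (between the two oxygens, or para to the hydroxyl), and over-iodination may occur, giving poor regioselectivity. The fallback sets out from 3 and turns the phenol oxygen into a weak director so that the benzyl ether alone steers the electrophile to its para position. Acetylation (Ac2O, pyridine, CH2Cl2) gives 3-(benzyloxy)-5-propylphenyl acetate F4. Iodination with NIS and catalytic TFA in MeCN should then give 5-(benzyloxy)-2-iodo-3-propylphenyl acetate F5. Methanolysis (K2CO3, MeOH, rt) rejoins the route at 4.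

3. Step 4. Carboxylation may occur in part at the carbon between the two hydroxyls, and the β-resorcylic acid may lose CO2 during hot or acidic handling. The fallback sets out from 1 and installs the carbon at the aldehyde oxidation level. Vilsmeier–Haack formylation (POCl3, DMF, MeCN, 0 °C to rt) should give N-[(2,4-dihydroxy-6-propylphenyl)methylidene]-N-methylmethanaminium chloride F6, formed para to one hydroxyl as with orcinol. Aqueous hydrolysis gives 2,4-dihydroxy-6-propylbenzaldehyde F7. Lindgren–Pinnick oxidation (NaClO2, NaH2PO4, sulfamic acid, aq. dioxane, 0 °C) rejoins the route at 6.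

**Further compounds**
F1 | step 6 | [4-(benzyloxy)-2-methoxy-6-propylphenyl]magnesium chloride | CCCc1cc(OCc2ccccc2)cc(OC)c1[Mg]Cl
F2 | step 6 | 4-(benzyloxy)-2-methoxy-6-propylbenzoic acid | CCCc1cc(OCc2ccccc2)cc(OC)c1C(=O)O
F3 | step 6 | 4-(benzyloxy)-2-methoxy-6-propylbenzoic trifluoroacetic anhydride | CCCc1cc(OCc2ccccc2)cc(OC)c1C(=O)OC(=O)C(F)(F)F
F4 | step 2 | 3-(benzyloxy)-5-propylphenyl acetate | CCCc1cc(OC(C)=O)cc(OCc2ccccc2)c1
F5 | step 2 | 5-(benzyloxy)-2-iodo-3-propylphenyl acetate | CCCc1cc(OCc2ccccc2)cc(OC(C)=O)c1I
F6 | step 4 | N-[(2,4-dihydroxy-6-propylphenyl)methylidene]-N-methylmethanaminium chloride | CCCc1cc(O)cc(O)c1C=[N+](C)C.[Cl-]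
F7 | step 4 | 2,4-dihydroxy-6-propylbenzaldehyde | CCCc1cc(O)cc(O)c1C=O
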